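The runs were computed from invented constants.

You cannot, it seems, load 1.48 times the substrate on the same catalyst and reach the same fraction reacted a mere 5.00 min later, yet the east run at 25.0 min and this flask at 30 min look set to do that.

| flask | substrate | free catalyst | remark | time |
|---|---|---|---|---|
| east | 0.54 M | 8 mM (in portions, 4) | run made earlier; portions every 8.0 min |  |
| west | 1.2 M | 8 mM (in portions, 4) | run made earlier; portions every 8.0 min |  |
| flask | 0.80 M | 8.0 mM (in portions, 4) | the portions of free catalyst follow each other after 8.0 min, the first at the start | 30 min |

| run | time / min | substrate / % | product / % |
|---|---|---|---|
| east | 3.00 | 95.9 | 4.0 |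
| east | 10.0 | 84.5 | 13.8 |
| east | 15.0 | 73.5 | 26.7 |
| east | 25.0 | 40.1 | 58.4 |
| east | 40.0 | 6.8 | 93.2 |
| west | 3.00 | 96.9 | 1.4 |
| west | 10.0 | 91.4 | 7.7 |
| west | 15.0 | 85.8 | 13.9 |
| west | 25.0 | 66.9 | 31.8 |
| west | 40.0 | 32.7 | 66.3 |

(standard deviation of a reading: 0.5 percentage points)

- the reaction counts as stopped when no species that holds the substrate changes by six tenths of a point or more over the second half of the time

- the state of affairs at 30 min: stopped, and by what, or still going (it is still moving / forward and back rates have come level / no working catalyst is left / all of the substrate has reacted)
- how much of the substrate has reacted by 30 min
- how much product there is at 30 min, in percent of the substrate charged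
- amount of product if the flask were left three thousand times as long, in percent of the substrate charged

The clock misleads when catalyst comes in portions. Counting each portion from its own addition gives 18.0 min at 30 min: this is the full-charge time, the minutes of the whole charge that equal the catalyst-minutes given. East at 25.0 min has had 13.0 min, so the flask has 1.38 times as much.

Now freeze two things: a ceiling V, the substrate the whole charge turns per minute when fully loaded, and H, the substrate level at which it works at half that. Then V × full-charge time = charge × fraction reacted + H × ln(charged/left). East and west both stand at 28.0 min after 40.0 min, and those readings give H = 0.194 M and V = 0.0366 M min⁻¹.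

East's 59.9% reacted would cost this flask 17.9 min of full-charge time, and it has 18.0 min. So I expect about that conversion, with product behind it by no more than 1.00% of this flask's substrate charge, which is what the whole catalyst charge could hold if each catalyst held one substrate. By the rule, the flask at that point would still be turning substrate at 0.0228 M min⁻¹, faster than the 0.0183 M min⁻¹ it turns at level H, so I expect it still moving. With east at 93.2% product by 40.0 min, I expect it to run on towards full conversion.

The forecast says it is still moving, with 60.8% reacted, 60.1% product and 99% in the end, and holds that “the catalyst shows no detectable death”. The flask gives: it is still moving, with 60.8% reacted, 60.1% product and 100% in the end.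

    substrate + free catalyst → catalyst intermediate (k = 0.593 L mol⁻¹ s⁻¹)
    catalyst intermediate → free catalyst + product (k = 0.0700 s⁻¹)
    2 free catalyst ⇌ resting dimer (K = 104 L mol⁻¹, k = 0.220 L mol⁻¹ s⁻¹)

The flask's conversion costs 18.3 min by the rule, against the 18.0 min it had. The neighbour charged with 0.0048 M of free catalyst keeps this substrate charge, so its catalyst-minutes at 30 min equal 10.8 min of this flask's full-charge time. Its 38.3% reacted costs 10.9 min by the same rule. At 30.0 min catalyst intermediate, the resting state of the round, holds 79.0% of that neighbour's catalyst charged, and 62% of its substrate is left unbound.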